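## Retrosynthetic overview

1. Target 26 ⇐ furanophane 22: the furan is opened at the very end with singlet oxygen to a ring-locked Z-ene-1,4-dione, both ketones are reduced with one CBS catalyst (C3, C6), and the 6-hydroxyl closes the γ-lactone.
2. 22 ⇐ bromo-aldehyde 18: the ten-membered carbocycle is closed as a [6](2,5)-furanophane by intramolecular indium Barbier allylation (C7–C8 bond; sets C7 and C8), then the 8-hydroxyl is acylated.
3. 18 ⇐ furfural 13 + methyl acrylate (Baylis–Hillman, rearranged allylic bromide); 13 ⇐ 2-lithio-3-methylfuran + epoxy triflate 9 (C2–C3 bond), then formylation.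
4. 9 ⇐ allylic alcohol 6 by Sharpless epoxidation (sets C1, C10, the source of absolute configuration); 6 ⇐ alkyne 3 by carboalumination.
5. Ring order: oxirane → ten-membered carbocycle (furan as a bridging unit) → furan destroyed → γ-lactone last.

Assumption: 3-methylfuran, silyl ether 3, methyl acrylate and isobutyric anhydride are bought; macrocycles are named with germacrane numbering (ring C1–C10; C11, C12, C13 = acrylate α-carbon, carboxyl carbon, methylene; C14 on C10; C15 on C4).

## Route

Step 1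
Reactants: 1 3-methylfuran
Product: 2 2-bromo-3-methylfuran
Conditions: NBS (1.0 equiv), DMF, −20 → 0 °C, dark; used promptly
Reagents that add atoms: N-bromosuccinimide, O=C1CCC(=O)N1Br
Why: Electrophilic aromatic bromination goes to the α-carbon next to the methyl group, the most activated position of 3-methylfuran (as with 3-methylthiophene), which fixes where the side chain will later be attached.

Step 2
Reactants: 3 tert-butyl(but-3-yn-1-yloxy)dimethylsilane
Product: 6 (E)-5-(tert-butyldimethylsilyloxy)-3-methylpent-2-en-1-ol, via alkenyldimethylalane 4 (not isolated), via lithium alkenylaluminate 5 (not isolated)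
Conditions: Me3Al (3 equiv), Cp2ZrCl2 (25 mol%), CH2Cl2, 0 °C → rt; n-BuLi, THF, −30 °C; (CH2O)n, −30 °C → rt; aqueous work-up
Reagents that add atoms: trimethylaluminium, C[Al](C)C; formaldehyde (as paraformaldehyde), C=O
Why: Negishi zirconium-catalysed carboalumination adds methyl and aluminium syn across the terminal alkyne, and the aluminate is hydroxymethylated with retention, so the trisubstituted alkene is E (this becomes the trans C1–C10 epoxide).

Step 3
Reactants: 6 (E)-5-(tert-butyldimethylsilyloxy)-3-methylpent-2-en-1-ol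
Product: 7 [(2S,3S)-3-[2-(tert-butyldimethylsilyloxy)ethyl]-3-methyloxiran-2-yl]methanol
Conditions: Ti(OiPr)4 (10 mol%), L-(+)-diethyl tartrate (12 mol%), t-BuOOH (2 equiv), 4 Å MS, CH2Cl2, −20 °C
Reagents that add atoms: tert-butyl hydroperoxide, CC(C)(C)OO
Why: Katsuki–Sharpless asymmetric epoxidation with L-(+)-tartrate gives the (2S,3S)-epoxy alcohol, the same sense as geraniol to (2S,3S)-epoxygeraniol, which sets C1 and C10 of the target (both S).

Step 4
Reactants: 7 [(2S,3S)-3-[2-(tert-butyldimethylsilyloxy)ethyl]-3-methyloxiran-2-yl]methanol; 2 2-bromo-3-methylfuran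
Product: 11 tert-butyldimethyl{2-[(2S,3S)-2-methyl-3-[(3-methylfuran-2-yl)methyl]oxiran-2-yl]ethoxy}silane, via lithium alkoxide 8 (not isolated), via epoxy triflate 9 (not isolated), via 2-lithio-3-methylfuran 10 (not isolated)
Conditions: 7, n-BuLi (1.0 equiv), THF, −78 °C; Tf2O (1.05 equiv), 10 min; cannulate into 10 [2 (1.3 equiv), n-BuLi (1.3 equiv), THF, −78 °C]; −78 → −30 °C
Reagents that add atoms: none
Why: SN2 alkylation of a heteroaryllithium (from bromine–lithium exchange) by a primary epoxy triflate, which at −78 °C reacts far faster than the trisubstituted epoxide; no stereocentre is touched.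

Step 5
Reactants: 11 tert-butyldimethyl{2-[(2S,3S)-2-methyl-3-[(3-methylfuran-2-yl)methyl]oxiran-2-yl]ethoxy}silane
Product: 13 5-{[(2S,3S)-3-[2-(tert-butyldimethylsilyloxy)ethyl]-3-methyloxiran-2-yl]methyl}-4-methylfuran-2-carbaldehyde, via 5-lithiofuran 12 (not isolated)
Conditions: n-BuLi (1.1 equiv), TMEDA, THF, −40 → −10 °C; DMF, −78 °C → rt; H2O
Reagents that add atoms: N,N-dimethylformamide, CN(C)C=O
Why: α-Lithiation of the only free furan α-position followed by formylation with DMF (Bouveault-type) installs the carbon that becomes C7; no stereocentre is touched.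

Step 6
Reactants: 13 5-{[(2S,3S)-3-[2-(tert-butyldimethylsilyloxy)ethyl]-3-methyloxiran-2-yl]methyl}-4-methylfuran-2-carbaldehyde; 14 methyl acrylate
Product: 15 methyl 2-{hydroxy[5-({(2S,3S)-3-[2-(tert-butyldimethylsilyloxy)ethyl]-3-methyloxiran-2-yl}methyl)-4-methylfuran-2-yl]methyl}prop-2-enoate (1:1 at the carbinol carbon)
Conditions: methyl acrylate (5 equiv), 1,4-diazabicyclo[2.2.2]octane (1 equiv), MeOH, rt, 5 d
Reagents that add atoms: methyl acrylate (14), C=CC(=O)OC
Why: Morita–Baylis–Hillman reaction of a furfural with an acrylate; the new carbinol centre is formed unselectively and is erased in step 7.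

Step 7
Reactants: 15 methyl 2-{hydroxy[5-({(2S,3S)-3-[2-(tert-butyldimethylsilyloxy)ethyl]-3-methyloxiran-2-yl}methyl)-4-methylfuran-2-yl]methyl}prop-2-enoate
Product: 16 methyl (2Z)-2-(bromomethyl)-3-[5-({(2S,3S)-3-[2-(tert-butyldimethylsilyloxy)ethyl]-3-methyloxiran-2-yl}methyl)-4-methylfuran-2-yl]prop-2-enoate
Conditions: NBS, Me2S (premixed, 0 °C), CH2Cl2; add 15, 0 °C → rt
Reagents that add atoms: N-bromosuccinimide, O=C1CCC(=O)N1Br
Why: Corey–Kim bromination of the doubly activated carbinol proceeds with allylic transposition (SN2') to the thermodynamically preferred Z bromide (furyl trans to the ester), under neutral conditions that spare the epoxide and the silyl ether.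

Step 8
Reactants: 16 methyl (2Z)-2-(bromomethyl)-3-[5-({(2S,3S)-3-[2-(tert-butyldimethylsilyloxy)ethyl]-3-methyloxiran-2-yl}methyl)-4-methylfuran-2-yl]prop-2-enoate
Product: 17 methyl (2Z)-2-(bromomethyl)-3-[5-{[(2S,3S)-3-(2-hydroxyethyl)-3-methyloxiran-2-yl]methyl}-4-methylfuran-2-yl]prop-2-enoate
Conditions: HF·pyridine, pyridine, THF, 0 °C
Reagents that add atoms: none
Why: Buffered fluoride desilylation removes the primary silyl ether without a basic fluoride source that would attack the allylic bromide or the epoxide.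

Step 9
Reactants: 17 methyl (2Z)-2-(bromomethyl)-3-[5-{[(2S,3S)-3-(2-hydroxyethyl)-3-methyloxiran-2-yl]methyl}-4-methylfuran-2-yl]prop-2-enoate
Product: 18 methyl (2Z)-2-(bromomethyl)-3-[4-methyl-5-{[(2S,3S)-3-methyl-3-(2-oxoethyl)oxiran-2-yl]methyl}furan-2-yl]prop-2-enoate
Conditions: Dess–Martin periodinane, pyridine, CH2Cl2, 0 °C; used crude at once
Reagents that add atoms: none
Why: Dess–Martin oxidation is neutral and fast, which is what the elimination-prone β,γ-epoxy aldehyde needs.

Step 10
Reactants: 18 methyl (2Z)-2-(bromomethyl)-3-[4-methyl-5-{[(2S,3S)-3-methyl-3-(2-oxoethyl)oxiran-2-yl]methyl}furan-2-yl]prop-2-enoate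
Product: 20 methyl (1S,7R,8R,10S)-1,10:3,6-diepoxy-8-hydroxygermacra-3,5,11(13)-trien-12-oate (furanophane hydroxy ester), via allylindium dibromide 19 (not isolated)
Conditions: indium powder (3 equiv), THF–H2O (3:1), rt, syringe-pump addition of 18 (final 2 mM)
Reagents that add atoms: none
Why: Intramolecular indium Barbier allylation through a closed six-membered chair transition state, where the retained Z geometry of the 2-carbomethoxyallyl-indium gives the syn C7/C8 relationship (as in intermolecular indium allylations with (Z)-3-aryl-2-(bromomethyl)acrylates), and the face relative to the epoxide is set by the rigid trans-epoxide in the forming ten-membered ring (the natural 7R,8R arrangement is expected but not assured).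

Step 11
Reactants: 20 methyl (1S,7R,8R,10S)-1,10:3,6-diepoxy-8-hydroxygermacra-3,5,11(13)-trien-12-oate; 21 isobutyric anhydride
Product: 22 methyl (1S,7R,8R,10S)-1,10:3,6-diepoxy-8-(2-methylpropanoyloxy)germacra-3,5,11(13)-trien-12-oate (furanophane isobutyrate)
Conditions: (i-PrCO)2O (1.5 equiv), Et3N, 4-(dimethylamino)pyridine (10 mol%), CH2Cl2, 0 °C
Reagents that add atoms: isobutyric anhydride (21), CC(C)C(=O)OC(=O)C(C)C
Why: Nucleophile-catalysed acylation of the secondary alcohol outruns lactonisation onto the methyl ester and leaves C8 untouched, so the ester is kept for the 6-hydroxyl.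

Step 12
Reactants: 22 methyl (1S,7R,8R,10S)-1,10:3,6-diepoxy-8-(2-methylpropanoyloxy)germacra-3,5,11(13)-trien-12-oate
Product: 26 (1S,3S,6R,7R,8R,10S,4Z)-1,10-epoxy-3-hydroxy-8-(2-methylpropanoyloxy)germacra-4,11(13)-dien-12,6-olide (target), via furan endoperoxide 23 (not isolated), via Z-enedione 24 (not isolated), via Z-enediol 25 (not isolated)
Conditions: O2, hν (visible), 5,10,15,20-tetraphenylporphyrin (1 mol%), CH2Cl2, −78 °C; PPh3 (1.05 equiv), −78 → −30 °C; (R)-2-methyl-CBS-oxazaborolidine [(R)-1-methyl-3,3-diphenyltetrahydro-1H,3H-pyrrolo[1,2-c][1,3,2]oxazaborole] (30 mol%), catecholborane (4 equiv), toluene, −78 → −40 °C; MeOH; aq. NaHCO3; pyridinium p-toluenesulfonate (10 mol%), CH2Cl2, rt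
Reagents that add atoms: dioxygen, O=O
Why: Proposed new method: the electron-rich trialkylfuran takes up singlet oxygen in a [4+2] cycloaddition much faster than the acrylate or any other group, PPh3 removes one peroxide oxygen to give the Z-enedione (the ten-membered ring cannot hold the E isomer), the (R)-CBS catalyst then reduces both enone carbonyls with the alkenyl group as the large substituent, which by the Corey model gives 3S and 6R from one catalyst, and the 6-hydroxyl closes the trans γ-lactone on the methyl ester; the closest known chemistry is furan photooxygenation/reduction to Z-ene-1,4-diones and CBS reduction of enones and of 1,4-diketones to C2-type diols.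

## Compound list

1 | 3-methylfuran | Cc1ccoc1 | starting material
2 | 2-bromo-3-methylfuran | Cc1ccoc1Br | intermediate
3 | tert-butyl(but-3-yn-1-yloxy)dimethylsilane | C#CCCO[Si](C)(C)C(C)(C)C | starting material
4 | (E)-[4-(tert-butyldimethylsilyloxy)-2-methylbut-1-en-1-yl]dimethylalane | C/C(CCO[Si](C)(C)C(C)(C)C)=C\[Al](C)C | intermediate
5 | lithium butyl[(E)-4-(tert-butyldimethylsilyloxy)-2-methylbut-1-en-1-yl]dimethylaluminate | [Li+].CCCC[Al-](C)(C)/C=C(\C)CCO[Si](C)(C)C(C)(C)C | intermediate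
6 | (E)-5-(tert-butyldimethylsilyloxy)-3-methylpent-2-en-1-ol | C/C(CCO[Si](C)(C)C(C)(C)C)=C\CO | intermediate
7 | [(2S,3S)-3-[2-(tert-butyldimethylsilyloxy)ethyl]-3-methyloxiran-2-yl]methanol | C[C@@]1(CCO[Si](C)(C)C(C)(C)C)O[C@H]1CO | intermediate
8 | lithium [(2S,3S)-3-[2-(tert-butyldimethylsilyloxy)ethyl]-3-methyloxiran-2-yl]methanolate | C[C@@]1(CCO[Si](C)(C)C(C)(C)C)O[C@H]1C[O-].[Li+] | intermediate
9 | [(2S,3S)-3-[2-(tert-butyldimethylsilyloxy)ethyl]-3-methyloxiran-2-yl]methyl trifluoromethanesulfonate | C[C@@]1(CCO[Si](C)(C)C(C)(C)C)O[C@H]1COS(=O)(=O)C(F)(F)F | intermediate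
10 | 2-lithio-3-methylfuran | Cc1ccoc1[Li] | intermediate
11 | tert-butyldimethyl{2-[(2S,3S)-2-methyl-3-[(3-methylfuran-2-yl)methyl]oxiran-2-yl]ethoxy}silane | C[C@@]1(CCO[Si](C)(C)C(C)(C)C)O[C@H]1Cc1occc1C | intermediate
12 | 5-lithio derivative of 11 (lithium at the free furan α-carbon) | C[C@@]1(CCO[Si](C)(C)C(C)(C)C)O[C@H]1Cc1oc([Li])cc1C | intermediate
13 | 5-{[(2S,3S)-3-[2-(tert-butyldimethylsilyloxy)ethyl]-3-methyloxiran-2-yl]methyl}-4-methylfuran-2-carbaldehyde | C[C@@]1(CCO[Si](C)(C)C(C)(C)C)O[C@H]1Cc1oc(C=O)cc1C | intermediate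
14 | methyl acrylate | C=CC(=O)OC | starting material
15 | methyl 2-{hydroxy[5-({(2S,3S)-3-[2-(tert-butyldimethylsilyloxy)ethyl]-3-methyloxiran-2-yl}methyl)-4-methylfuran-2-yl]methyl}prop-2-enoate (both carbinol epimers) | C[C@@]1(CCO[Si](C)(C)C(C)(C)C)O[C@H]1Cc1oc(C(O)C(=C)C(=O)OC)cc1C | intermediate
16 | methyl (2Z)-2-(bromomethyl)-3-[5-({(2S,3S)-3-[2-(tert-butyldimethylsilyloxy)ethyl]-3-methyloxiran-2-yl}methyl)-4-methylfuran-2-yl]prop-2-enoate | C[C@@]1(CCO[Si](C)(C)C(C)(C)C)O[C@H]1Cc1oc(/C=C(\CBr)C(=O)OC)cc1C | intermediate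
17 | methyl (2Z)-2-(bromomethyl)-3-[5-{[(2S,3S)-3-(2-hydroxyethyl)-3-methyloxiran-2-yl]methyl}-4-methylfuran-2-yl]prop-2-enoate | C[C@@]1(CCO)O[C@H]1Cc1oc(/C=C(\CBr)C(=O)OC)cc1C | intermediate
18 | methyl (2Z)-2-(bromomethyl)-3-[4-methyl-5-{[(2S,3S)-3-methyl-3-(2-oxoethyl)oxiran-2-yl]methyl}furan-2-yl]prop-2-enoate | C[C@@]1(CC=O)O[C@H]1Cc1oc(/C=C(\CBr)C(=O)OC)cc1C | intermediate
19 | allylindium dibromide from 18 (InBr2 in place of Br) | C[C@@]1(CC=O)O[C@H]1Cc1oc(/C=C(\C[In](Br)Br)C(=O)OC)cc1C | intermediate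
20 | methyl (1S,7R,8R,10S)-1,10:3,6-diepoxy-8-hydroxygermacra-3,5,11(13)-trien-12-oate | COC(=O)C(=C)[C@H]1c2cc(C)c(o2)C[C@@H]3O[C@@]3(C)C[C@H]1O | intermediate
21 | isobutyric anhydride | CC(C)C(=O)OC(=O)C(C)C | starting material
22 | methyl (1S,7R,8R,10S)-1,10:3,6-diepoxy-8-(2-methylpropanoyloxy)germacra-3,5,11(13)-trien-12-oate | COC(=O)C(=C)[C@H]1c2cc(C)c(o2)C[C@@H]3O[C@@]3(C)C[C@H]1OC(=O)C(C)C | intermediate
23 | methyl (1S,7R,8R,10S)-1,10:3,6-diepoxy-3,6-epidioxy-8-(2-methylpropanoyloxy)germacra-4,11(13)-dien-12-oate (either face at C3/C6; both give 24) | COC(=O)C(=C)[C@H]1C23C=C(C)C(O2)(OO3)C[C@@H]4O[C@@]4(C)C[C@H]1OC(=O)C(C)C | intermediate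
24 | methyl (1S,7R,8R,10S,4Z)-1,10-epoxy-8-(2-methylpropanoyloxy)-3,6-dioxogermacra-4,11(13)-dien-12-oate | COC(=O)C(=C)[C@H]1C(=O)/C=C(/C)C(=O)C[C@@H]2O[C@@]2(C)C[C@H]1OC(=O)C(C)C | intermediate
25 | methyl (1S,3S,6R,7S,8R,10S,4Z)-1,10-epoxy-3,6-dihydroxy-8-(2-methylpropanoyloxy)germacra-4,11(13)-dien-12-oate (7S only by priority change; same geometry as 7R in 24 and 26) | COC(=O)C(=C)[C@H]1[C@H](O)/C=C(/C)[C@@H](O)C[C@@H]2O[C@@]2(C)C[C@H]1OC(=O)C(C)C | intermediate
26 | (1S,3S,6R,7R,8R,10S,4Z)-1,10-epoxy-3-hydroxy-8-(2-methylpropanoyloxy)germacra-4,11(13)-dien-12,6-olide | C=C1C(=O)O[C@@H]2/C=C(/C)[C@@H](O)C[C@@H]3O[C@@]3(C)C[C@@H](OC(=O)C(C)C)[C@@H]12 | target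

## Step count and weak points

Total: 12 steps. Longest linear sequence: 11 steps (steps 2–12 from silyl ether 3); step 1 is a one-step side branch.

**Step 12** is the most likely to fail. The enedione 24 has an acidic C7–H next to a β-acyloxy group, so it can epimerise or eliminate. The catalyst must also treat the alkenyl group as the large group at both ketones, although C7 is a branched carbon. Fallback: set out from 22 and open the furan as before to 24, but reduce with NaBH4/CeCl3·7H2O in MeOH at −78 °C, so that C6 is set by the ring and not by a catalyst. This gives the diol as a C3-epimer mixture F1, which lactonises with pyridinium p-toluenesulfonate to the lactone C3-epimer mixture F2. MnO2 in CH2Cl2 then oxidises the allylic 3-hydroxyl of both epimers to the single 3-oxo lactone F3. In F3 the ketone lies between a methyl-bearing alkenyl group and a CH2 group, so (R)-CBS/catecholborane reduction is reliably catalyst-controlled and returns to the route at 26.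

**Step 10** is the second risk. The ten-membered ring is closed onto a rigid furan and a trans-epoxide, and the face selectivity relative to the epoxide is not secured by precedent. If the wrong syn diastereomer forms it is at least separable and enantiopure. Fallback: set out from 15 and acetylate it (Ac2O, 4-(dimethylamino)pyridine) to the Baylis–Hillman acetate F4. Remove the silyl group with HF·pyridine to give the alcohol F5 and oxidise with Dess–Martin periodinane to the acetate aldehyde F6. Close the ring by palladium-catalysed umpolung allylation (Pd(PPh3)4 5 mol%, Et2Zn, THF, high dilution), the method that closes epoxide-bearing germacrane ten-membered rings. The π-allylpalladium species is transmetallated to the allyl(ethyl)zinc F7, which adds to the aldehyde and returns to the route at 20.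

**Step 5** is the third risk. Butyllithium is used next to a trisubstituted epoxide, and deprotonation of the furfurylic CH2 instead of the ring would open the epoxide by β-elimination. Fallback: set out from 2 and install the formyl carbon before the fragments are joined. Vilsmeier formylation (POCl3, DMF) of 2 gives 5-bromo-4-methylfuran-2-carbaldehyde F8, and MeOH with pyridinium p-toluenesulfonate and 3 Å sieves gives the dimethyl acetal F9. Bromine–lithium exchange (n-BuLi, THF, −78 °C) gives the lithio acetal F10, which is alkylated by epoxy triflate 9 (made as in step 4) to the coupled acetal F11. Mild hydrolysis (pyridinium p-toluenesulfonate, wet acetone) returns to the route at 13 without any organolithium meeting the epoxide after the coupling.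

## Further compounds

F1 | step 12 | methyl (1S,6R,7S,8R,10S,4Z)-1,10-epoxy-3,6-dihydroxy-8-(2-methylpropanoyloxy)germacra-4,11(13)-dien-12-oate, C3-epimer mixture | COC(=O)C(=C)[C@H]1[C@H](O)/C=C(/C)C(O)C[C@@H]2O[C@@]2(C)C[C@H]1OC(=O)C(C)C
F2 | step 12 | (1S,6R,7R,8R,10S,4Z)-1,10-epoxy-3-hydroxy-8-(2-methylpropanoyloxy)germacra-4,11(13)-dien-12,6-olide, C3-epimer mixture | C=C1C(=O)O[C@@H]2/C=C(/C)C(O)C[C@@H]3O[C@@]3(C)C[C@@H](OC(=O)C(C)C)[C@@H]12
F3 | step 12 | (1S,6R,7R,8R,10S,4Z)-1,10-epoxy-8-(2-methylpropanoyloxy)-3-oxogermacra-4,11(13)-dien-12,6-olide | C=C1C(=O)O[C@@H]2/C=C(/C)C(=O)C[C@@H]3O[C@@]3(C)C[C@@H](OC(=O)C(C)C)[C@@H]12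
F4 | step 10 | methyl 2-{acetoxy[5-({(2S,3S)-3-[2-(tert-butyldimethylsilyloxy)ethyl]-3-methyloxiran-2-yl}methyl)-4-methylfuran-2-yl]methyl}prop-2-enoate | C[C@@]1(CCO[Si](C)(C)C(C)(C)C)O[C@H]1Cc1oc(C(OC(C)=O)C(=C)C(=O)OC)cc1C
F5 | step 10 | methyl 2-{acetoxy[5-{[(2S,3S)-3-(2-hydroxyethyl)-3-methyloxiran-2-yl]methyl}-4-methylfuran-2-yl]methyl}prop-2-enoate | C[C@@]1(CCO)O[C@H]1Cc1oc(C(OC(C)=O)C(=C)C(=O)OC)cc1C
F6 | step 10 | methyl 2-{acetoxy[4-methyl-5-{[(2S,3S)-3-methyl-3-(2-oxoethyl)oxiran-2-yl]methyl}furan-2-yl]methyl}prop-2-enoate | C[C@@]1(CC=O)O[C@H]1Cc1oc(C(OC(C)=O)C(=C)C(=O)OC)cc1C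
F7 | step 10 | allyl(ethyl)zinc from F6 (ethylzinc on the acrylate CH2) | C[C@@]1(CC=O)O[C@H]1Cc1oc(/C=C(\C[Zn]CC)C(=O)OC)cc1C
F8 | step 5 | 5-bromo-4-methylfuran-2-carbaldehyde | Cc1cc(C=O)oc1Br
F9 | step 5 | 2-bromo-5-(dimethoxymethyl)-3-methylfuran | COC(OC)c1cc(C)c(Br)o1
F10 | step 5 | 5-(dimethoxymethyl)-2-lithio-3-methylfuran | COC(OC)c1cc(C)c([Li])o1
F11 | step 5 | tert-butyl{2-[(2S,3S)-3-{[5-(dimethoxymethyl)-3-methylfuran-2-yl]methyl}-2-methyloxiran-2-yl]ethoxy}dimethylsilane | C[C@@]1(CCO[Si](C)(C)C(C)(C)C)O[C@H]1Cc1oc(C(OC)OC)cc1C
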